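**Retrosynthetic overview**
1. Target 16 is (2S)-5,7-dihydroxy-4'-methoxy-8,3'-diprenylflavanone. The C4 ketone is traced back to a C4 methyl ether (13) and the two phenols to TBS ethers.
2. Feature used: in pyranone ring C, the atoms O1–C8a–C4a–C4 are the oxygen, two ring carbons and methide carbon of an alkoxy o-quinone methide built on phloroglucinol ring A, and C2–C3 is the vinyl group of a 4-methoxystyrene. One hetero-[4+2] forms C3–C4 and O1–C2, closes ring C (the only ring made in the route) and sets C2.
3. Diene precursor 7: 2,4,6-trihydroxybenzaldehyde is bis-silylated, the remaining hydroxyl is converted to a 1,1-dimethylpropargyl ether, then semi-hydrogenation and aromatic Claisen rearrangement put the prenyl group on the only free ortho carbon (future C8).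
4. Dienophile 10: 3-bromo-4-methoxybenzaldehyde, Stille prenylation, Wittig methylenation.
5. After the cycloaddition: C4–OMe to C4–OH, oxidation to the ketone, buffered desilylation.

Key step: step 7

Assumption: the sense of induction of the phosphoric acid cannot be derived from precedent; TRIP, 3,3'-bis(2,4,6-triisopropylphenyl)-1,1'-binaphthyl-2,2'-diyl hydrogen phosphate, is taken as the enantiomer with which the 2S adduct predominates.

**Route**

Step 1
Reactants: 1 2,4,6-trihydroxybenzaldehyde
Product: 2 2-hydroxy-4,6-bis(tert-butyldimethylsilyloxy)benzaldehyde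
Conditions: TBSCl (2.1 equiv), iPr2NEt (2.5 equiv), CH2Cl2/DMF, 0 °C to rt
Reagents that add atoms: tert-butyldimethylsilyl chloride, CC(C)(C)[Si](C)(C)Cl
Why: Silyl ether formation; the para hydroxyl and one of the two equivalent ortho hydroxyls should react, after which the last hydroxyl is held in a hydrogen bond to the formyl oxygen and stays free.

Step 2
Reactants: 2 2-hydroxy-4,6-bis(tert-butyldimethylsilyloxy)benzaldehyde, 3 3-chloro-3-methylbut-1-yne
Product: 4 2-(2-methylbut-3-yn-2-yloxy)-4,6-bis(tert-butyldimethylsilyloxy)benzaldehyde
Conditions: 3 (1.5 equiv), DBU (1.6 equiv), CuCl2·2H2O (1 mol%), dry MeCN, 0 °C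
Reagents that add atoms: none
Why: Copper-catalysed propargylic etherification; the copper acetylide of 3 ionises to a copper allenylidene that the acidic ortho-formyl phenoxide attacks at the tertiary carbon, and the cold anhydrous medium is chosen to spare the aryl silyl ethers.

Step 3
Reactants: 4 2-(2-methylbut-3-yn-2-yloxy)-4,6-bis(tert-butyldimethylsilyloxy)benzaldehyde
Product: 5 2-(2-methylbut-3-en-2-yloxy)-4,6-bis(tert-butyldimethylsilyloxy)benzaldehyde
Conditions: H2 (1 atm), Pd/CaCO3 poisoned with Pb(OAc)2, quinoline, EtOAc, rt
Reagents that add atoms: none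
Why: Lindlar semi-hydrogenation; the poisoned palladium surface should stop at the terminal alkene and leave the aldehyde and the silyl ethers untouched.

Step 4
Reactants: 5 2-(2-methylbut-3-en-2-yloxy)-4,6-bis(tert-butyldimethylsilyloxy)benzaldehyde
Product: 7 2-hydroxy-3-(3-methylbut-2-enyl)-4,6-bis(tert-butyldimethylsilyloxy)benzaldehyde, via Claisen dienone 6 (not isolated)
Conditions: PhMe, 110 °C
Reagents that add atoms: none
Why: Aromatic Claisen rearrangement; the [3,3] shift of the 1,1-dimethylallyl ether delivers the allyl terminus to C3, the only ortho carbon bearing hydrogen, with allylic inversion to the linear prenyl group, and dienone 6 enolises to the chelated phenol 7.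

Step 5
Reactants: 8 3-bromo-4-methoxybenzaldehyde
Product: 9 4-methoxy-3-(3-methylbut-2-enyl)benzaldehyde
Conditions: Bu3SnCH2CH=CMe2 (1.2 equiv), Pd(PPh3)4 (5 mol%), DMF, 100 °C
Reagents that add atoms: tributyl(3-methylbut-2-enyl)stannane, CCCC[Sn](CCCC)(CCCC)CC=C(C)C
Why: Stille cross-coupling; oxidative addition of zerovalent palladium into the C–Br bond, transfer of the prenyl group from tin and reductive elimination at the unhindered allyl terminus should give the linear prenyl arene, with the aldehyde tolerated.

Step 6
Reactants: 9 4-methoxy-3-(3-methylbut-2-enyl)benzaldehyde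
Product: 10 4-methoxy-3-(3-methylbut-2-enyl)styrene
Conditions: Ph3PCH3Br (1.3 equiv), KOtBu (1.25 equiv), THF, 0 °C to rt
Reagents that add atoms: methyltriphenylphosphonium bromide, C[P+](c1ccccc1)(c1ccccc1)c1ccccc1.[Br-]
Why: Wittig methylenation; the non-stabilised ylide converts the aldehyde into the terminal alkene without touching the prenyl group or the aryl ether.

Step 7
Reactants: 7 2-hydroxy-3-(3-methylbut-2-enyl)-4,6-bis(tert-butyldimethylsilyloxy)benzaldehyde, 10 4-methoxy-3-(3-methylbut-2-enyl)styrene
Product: 13 (2S,4S)-4-methoxy-2-[4-methoxy-3-(3-methylbut-2-enyl)phenyl]-8-(3-methylbut-2-enyl)-5,7-bis(tert-butyldimethylsilyloxy)chroman (2,4-cis), via dimethyl acetal 11 (not isolated), via methoxy o-quinone methide 12 (not isolated)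
Conditions: TRIP (10 mol%, the enantiomer that gives the 2S,4S configuration), HC(OMe)3 (2 equiv), 10 (1.5 equiv), 5 Å MS, PhMe, −20 °C
Reagents that add atoms: trimethyl orthoformate, COC(OC)OC
Why: Proposed new method: the phosphoric acid and trimethyl orthoformate convert 7 into acetal 11, which loses methanol to the phenol-bearing methoxycarbenium ion, the O-protonated form of o-quinone methide 12, held as a contact ion pair whose phosphate also hydrogen-bonds the phenolic OH. The CH2 terminus of styrene 10 adds to the carbenium carbon (C3–C4 bond) and the developing p-methoxybenzylic cation is captured by the phenol oxygen (O1–C2 bond), an asynchronous inverse-demand hetero-[4+2] that closes the six-membered pyran ring in one event. The closest known reaction types are the achiral-acid coupling of salicylaldehydes, orthoformates and styrenes to racemic cis-4-alkoxyflavans and chiral phosphoric acid-controlled cycloadditions of o-quinone methides; new here is enantiocontrol over an acetal-derived alkoxy o-quinone methide with a styrene that offers the catalyst no hydrogen-bond donor. C4 is set by the face of the carbenium ion left open by the 3,3'-aryl groups of the bound phosphate, and C2 follows from it through the endo, chair-like closure with the aryl group pseudo-equatorial that gives the 2,4-cis adduct, so facial control at C4 is relayed to the S configuration at C2. The step needs regioselectivity, secured by polarity (nucleophilic CH2 to C4, oxygen to the benzylic carbon), and chemoselectivity for the styrene over the three prenyl alkenes and over acid cyclisation of the phenol onto its ortho prenyl group, secured by the higher nucleophilicity of the p-methoxystyrene and by a weak acid at low temperature. Any 2,4-trans isomer should be removed by chromatography, since in a stepwise closure it may carry the opposite C2 configuration.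

Step 8
Reactants: 13 (2S,4S)-4-methoxy-2-[4-methoxy-3-(3-methylbut-2-enyl)phenyl]-8-(3-methylbut-2-enyl)-5,7-bis(tert-butyldimethylsilyloxy)chroman
Product: 14 (2S)-2-[4-methoxy-3-(3-methylbut-2-enyl)phenyl]-8-(3-methylbut-2-enyl)-5,7-bis(tert-butyldimethylsilyloxy)chroman-4-ol (both C4 epimers)
Conditions: TsOH·H2O (5 mol%), THF/H2O 5:1, 0 °C to rt
Reagents that add atoms: water, O
Why: SN1 solvolysis of a benzylic methyl ether; the C4 cation is stabilised by O1 and the 5- and 7-silyloxy groups and should ionise far more readily than the C2–O1 bond, water in large excess captures it, and the C4 configuration is irrelevant because both epimers converge in step 9.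

Step 9
Reactants: 14 (2S)-2-[4-methoxy-3-(3-methylbut-2-enyl)phenyl]-8-(3-methylbut-2-enyl)-5,7-bis(tert-butyldimethylsilyloxy)chroman-4-ol
Product: 15 (2S)-2-[4-methoxy-3-(3-methylbut-2-enyl)phenyl]-8-(3-methylbut-2-enyl)-5,7-bis(tert-butyldimethylsilyloxy)chroman-4-one
Conditions: Dess–Martin periodinane (1.3 equiv), NaHCO3, CH2Cl2, 0 °C to rt
Reagents that add atoms: none
Why: Dess–Martin oxidation of the secondary benzylic alcohol under near-neutral buffered conditions, which should leave the prenyl alkenes and silyl ethers intact and give no base strong enough to open the ring by retro-oxa-Michael reaction at C2.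

Step 10
Reactants: 15 (2S)-2-[4-methoxy-3-(3-methylbut-2-enyl)phenyl]-8-(3-methylbut-2-enyl)-5,7-bis(tert-butyldimethylsilyloxy)chroman-4-one
Product: 16 (2S)-5,7-dihydroxy-2-[4-methoxy-3-(3-methylbut-2-enyl)phenyl]-8-(3-methylbut-2-enyl)chroman-4-one
Conditions: TBAF (2.4 equiv), AcOH (2.6 equiv), THF, 0 °C
Reagents that add atoms: none
Why: Fluoride cleavage of the aryl silyl ethers; acetic acid protonates the phenoxides as they form, so the chalcone/flavanone equilibrium that would racemise C2 should not be opened, and neither the prenyl groups nor the methyl ether react.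

**Compound list**
1 | 2,4,6-trihydroxybenzaldehyde | O=Cc1c(O)cc(O)cc1O | starting material
2 | 2-hydroxy-4,6-bis(tert-butyldimethylsilyloxy)benzaldehyde | O=Cc1c(O)cc(O[Si](C)(C)C(C)(C)C)cc1O[Si](C)(C)C(C)(C)C | intermediate
3 | 3-chloro-3-methylbut-1-yne | CC(C)(Cl)C#C | starting material
4 | 2-(2-methylbut-3-yn-2-yloxy)-4,6-bis(tert-butyldimethylsilyloxy)benzaldehyde | O=Cc1c(OC(C)(C)C#C)cc(O[Si](C)(C)C(C)(C)C)cc1O[Si](C)(C)C(C)(C)C | intermediate
5 | 2-(2-methylbut-3-en-2-yloxy)-4,6-bis(tert-butyldimethylsilyloxy)benzaldehyde | O=Cc1c(OC(C)(C)C=C)cc(O[Si](C)(C)C(C)(C)C)cc1O[Si](C)(C)C(C)(C)C | intermediate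
6 | 2,4-bis(tert-butyldimethylsilyloxy)-5-(3-methylbut-2-enyl)-6-oxocyclohexa-1,3-diene-1-carbaldehyde (Claisen dienone, racemic at C5, not isolated) | O=CC1=C(O[Si](C)(C)C(C)(C)C)C=C(O[Si](C)(C)C(C)(C)C)C(CC=C(C)C)C1=O | intermediate
7 | 2-hydroxy-3-(3-methylbut-2-enyl)-4,6-bis(tert-butyldimethylsilyloxy)benzaldehyde | O=Cc1c(O)c(CC=C(C)C)c(O[Si](C)(C)C(C)(C)C)cc1O[Si](C)(C)C(C)(C)C | intermediate
8 | 3-bromo-4-methoxybenzaldehyde | COc1ccc(C=O)cc1Br | starting material
9 | 4-methoxy-3-(3-methylbut-2-enyl)benzaldehyde | COc1ccc(C=O)cc1CC=C(C)C | intermediate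
10 | 4-methoxy-3-(3-methylbut-2-enyl)styrene | COc1ccc(C=C)cc1CC=C(C)C | intermediate
11 | 2-(dimethoxymethyl)-6-(3-methylbut-2-enyl)-3,5-bis(tert-butyldimethylsilyloxy)phenol (not isolated) | COC(OC)c1c(O)c(CC=C(C)C)c(O[Si](C)(C)C(C)(C)C)cc1O[Si](C)(C)C(C)(C)C | intermediate
12 | (E)-6-(methoxymethylidene)-2-(3-methylbut-2-enyl)-3,5-bis(tert-butyldimethylsilyloxy)cyclohexa-2,4-dien-1-one (not isolated; reacts as its O-protonated ion pair) | CO/C=C1/C(=O)C(CC=C(C)C)=C(O[Si](C)(C)C(C)(C)C)C=C1O[Si](C)(C)C(C)(C)C | intermediate
13 | (2S,4S)-4-methoxy-2-[4-methoxy-3-(3-methylbut-2-enyl)phenyl]-8-(3-methylbut-2-enyl)-5,7-bis(tert-butyldimethylsilyloxy)chroman (2,4-cis) | COc1ccc([C@@H]2C[C@H](OC)c3c(O[Si](C)(C)C(C)(C)C)cc(O[Si](C)(C)C(C)(C)C)c(CC=C(C)C)c3O2)cc1CC=C(C)C | intermediate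
14 | (2S)-2-[4-methoxy-3-(3-methylbut-2-enyl)phenyl]-8-(3-methylbut-2-enyl)-5,7-bis(tert-butyldimethylsilyloxy)chroman-4-ol (C4 not defined, both epimers) | COc1ccc([C@@H]2CC(O)c3c(O[Si](C)(C)C(C)(C)C)cc(O[Si](C)(C)C(C)(C)C)c(CC=C(C)C)c3O2)cc1CC=C(C)C | intermediate
15 | (2S)-2-[4-methoxy-3-(3-methylbut-2-enyl)phenyl]-8-(3-methylbut-2-enyl)-5,7-bis(tert-butyldimethylsilyloxy)chroman-4-one | COc1ccc([C@@H]2CC(=O)c3c(O[Si](C)(C)C(C)(C)C)cc(O[Si](C)(C)C(C)(C)C)c(CC=C(C)C)c3O2)cc1CC=C(C)C | intermediate
16 | (2S)-5,7-dihydroxy-2-[4-methoxy-3-(3-methylbut-2-enyl)phenyl]-8-(3-methylbut-2-enyl)chroman-4-one | COc1ccc([C@@H]2CC(=O)c3c(O)cc(O)c(CC=C(C)C)c3O2)cc1CC=C(C)C | target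

**Step count**
Total: 10 steps. Longest linear sequence: 8 steps (steps 1–4, then 7–10); steps 5–6 form the second branch.

**Steps most likely to fail**

1. Step 7 (proposed new method). The phosphate may discriminate poorly between the two faces of the carbenium ion, because the styrene gives it no second binding point. An uncatalysed or loosely ion-paired background reaction may add racemic product. Reversible acid ionisation of the C2–O1 bond may erode the configuration after ring closure. Oligomerisation of the electron-rich styrene may compete. Fallback with known chemistry: starting from 7 and 10, the same three-component coupling is run with an achiral acid (diphenyl phosphate or TsOH·H2O in catalytic amount, HC(OMe)3, CH2Cl2, 0 °C), the established route to racemic cis-4-alkoxyflavans. This should give 13 together with its mirror image, the (2R,4R)-enantiomer of 13 F1. The two are separated by preparative chromatography on a chiral stationary phase (cellulose tris(3,5-dimethylphenylcarbamate)), and the route is rejoined at 13. Catalyst control is thus replaced by racemic synthesis plus resolution.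

2. Step 8. The C4 cation may lose a C3 proton instead of adding water, giving the flav-3-ene. The aqueous acid may also start to cleave the silyl ethers or ionise the p-methoxybenzylic C2–O1 bond, with loss of enantiopurity. Fallback: starting from 13, the C4–H bond is oxidised directly with DDQ (1.5–2 equiv) in CH2Cl2/pH 7 phosphate buffer at 0 °C. Hydride abstraction at C4 (activated by the methoxy group and ring A) gives the methoxy-stabilised cation, water adds, and the hemiketal collapses to the ketone with loss of methanol. The route is rejoined at 15 and compound 14 is bypassed; no acid is present and no new compound is made (F0).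

3. Step 2. O-Alkylation of the hindered, hydrogen-bonded phenoxide may be slow, and the amidine base may cleave or scramble the aryl silyl ethers before the ether forms. Fallback: starting from 2, a neutral decarboxylative allylic etherification is used instead. tert-Butyl 2-methylbut-3-en-2-yl carbonate F2 (prepared from 2-methylbut-3-en-2-ol, n-BuLi and Boc2O) and the zerovalent palladium catalyst Pd(PPh3)4 (3 mol%) in THF at 0 °C should give the branched 1,1-dimethylallyl ether under kinetic control, since the phenol attacks the more substituted terminus of the dimethylallyl palladium intermediate. The route is rejoined at 5, so alkyne 4 and step 3 are bypassed and no external base is needed.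

**Further compounds**
F1 | step 7 | (2R,4R)-4-methoxy-2-[4-methoxy-3-(3-methylbut-2-enyl)phenyl]-8-(3-methylbut-2-enyl)-5,7-bis(tert-butyldimethylsilyloxy)chroman (enantiomer of 13) | COc1ccc([C@H]2C[C@@H](OC)c3c(O[Si](C)(C)C(C)(C)C)cc(O[Si](C)(C)C(C)(C)C)c(CC=C(C)C)c3O2)cc1CC=C(C)C
F0 | step 8 | none | none
F2 | step 2 | tert-butyl 2-methylbut-3-en-2-yl carbonate | CC(C)(C)OC(=O)OC(C)(C)C=C
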